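## Retrosynthetic overview

1. The malate ester C–O bond is made last: ω-alcohol 8 opens O-trifluoroacetyl-(R)-malic anhydride at C-1, so the malate needs no protecting groups.
2. The γ-lactone is the only ring and is formed in step 4, when one hydrogenation saturates an alkyne, removes all three benzyl groups and unveils a γ-hydroxy ortho ester that lactonises.
3. Key C–C bond (lactone C3–C4): the zinc acetylide of 3,3,3-triethoxypropyne, a propionate homoenolate equivalent, adds to the ketone carbon of racemic 3-alkyl-2-oxosuccinate 4 under chiral zinc catalysis with dynamic kinetic resolution, setting both stereocenters at once.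
4. Keto diester 4 comes from a crossed Claisen condensation of benzyl 12-(benzyloxy)dodecanoate with dibenzyl oxalate; the ester comes from 12-hydroxydodecanoic acid.

Assumption: the (1S,2S) antipode of the amino-alcohol ligand is taken as the one that delivers the carbinol configuration of 6; both antipodes are available, so the sense is fixed on the first run.

## Route

Step 1
Reactants: 1 12-hydroxydodecanoic acid
Product: 2 benzyl 12-(benzyloxy)dodecanoate
Conditions: NaH (2.4 equiv), BnBr (2.3 equiv), Bu4NI (cat.), DMF, 0 °C to rt
Reagents that add atoms: benzyl bromide, BrCc1ccccc1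
Why: Williamson etherification plus carboxylate O-alkylation in one pot: the disodium alkoxide–carboxylate is benzylated at both oxygens, giving groups that all leave later in a single hydrogenolysis; no stereocenter is involved.

Step 2
Reactants: 2 benzyl 12-(benzyloxy)dodecanoate; 3 dibenzyl oxalate
Product: 4 dibenzyl 2-[10-(benzyloxy)decyl]-3-oxobutanedioate (racemic)
Conditions: LiN(iPr)2 (1.1 equiv), THF, −78 °C; cannulate into 3 (1.5 equiv), THF, −78 °C; AcOH quench
Reagents that add atoms: none
Why: Crossed Claisen condensation: the lithium enolate of 2 acylates the non-enolisable, highly electrophilic oxalate (inverse addition into excess 3 prevents double addition), and the new chain-bearing stereocenter is formed racemic and stays labile through keto–enol exchange, which step 3 exploits.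

Step 3
Reactants: 4 dibenzyl 2-[10-(benzyloxy)decyl]-3-oxobutanedioate (racemic); 5 3,3,3-triethoxyprop-1-yne
Product: 6 dibenzyl (2R,3S)-3-[10-(benzyloxy)decyl]-2-hydroxy-2-(3,3,3-triethoxyprop-1-yn-1-yl)butanedioate
Conditions: Zn(OTf)2 (20 mol%), (1S,2S)-3-(tert-butyldimethylsilyloxy)-2-(dimethylamino)-1-(4-nitrophenyl)propan-1-ol (22 mol%), Et3N (30 mol%), 5 (2 equiv), toluene, 50 °C
Reagents that add atoms: none
Why: Proposed new method: a Carreira-type catalytic zinc-acetylide alkynylation run as a dynamic kinetic resolution, in which the ortho-ester alkyne serves as a propionate β-anion (homoenolate) equivalent attacking the ketone carbon; Et3N and zinc enolise the chain-bearing carbon of 4 faster than addition occurs, the chiral zinc amino-alkoxide selects the carbonyl face and sets the carbinol centre (2R), and six-ring zinc chelation between the ketone and the neighbouring ester places the acetylide anti to the decyl chain so that only the (S)-configured enantiomer of 4 is consumed (3S, the like relationship of the target); the alkyne is not a Michael acceptor, so the acidic C–H of 4 meets no competing electrophile; the closest known reaction types are the Zn(OTf)2/amino-alcohol/Et3N enantioselective alkynylation of α-keto esters and the dynamic kinetic resolution of β-stereogenic α-keto esters in transfer hydrogenation and carbene-catalysed additions.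

Step 4
Reactants: 6 dibenzyl (2R,3S)-3-[10-(benzyloxy)decyl]-2-hydroxy-2-(3,3,3-triethoxyprop-1-yn-1-yl)butanedioate
Product: 8 (2S)-2-[(1S)-1-carboxy-11-hydroxyundecyl]-5-oxooxolane-2-carboxylic acid, via saturated hydroxy ortho ester diacid 7 (not isolated)
Conditions: H2 (1 atm), 10% Pd/C, THF–H2O (9:1), rt; filter; 1 M aq. HCl, rt
Reagents that add atoms: water, O
Why: Heterogeneous hydrogenation/hydrogenolysis followed by ortho-ester hydrolysis–lactonisation: Pd/C saturates the alkyne and cleaves the two benzyl esters and the benzyl ether, then aqueous acid turns the γ-hydroxy ortho ester into the five-membered lactone through the cyclic ortho ester (the lactone carbonyl oxygen comes from water), and both stereocenters stay untouched because no base is present and no bond to them is broken.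

Step 5
Reactants: 8 (2S)-2-[(1S)-1-carboxy-11-hydroxyundecyl]-5-oxooxolane-2-carboxylic acid; 9 (R)-malic acid
Product: 12 (2S)-2-[(1S)-1-carboxy-11-{[(2R)-3-carboxy-2-hydroxypropanoyl]oxy}undecyl]-5-oxooxolane-2-carboxylic acid, via O-trifluoroacetyl malic anhydride 10 (not isolated), via O-trifluoroacetyl malate ester 11 (not isolated)
Conditions: 9 (3 equiv), (CF3CO)2O, 0 °C to rt, evaporate; 8, THF, rt to 40 °C; then THF–H2O, rt
Reagents that add atoms: none
Why: Regioselective cyclic-anhydride alcoholysis (the O-trifluoroacetyl malic anhydride route to malic acid 1-monoesters): the carbonyl next to the CF3CO2-bearing carbon of 10 is the more electrophilic, so the only alcohol of 8 opens it there while the hindered free acids do not react, and water then cleaves the labile trifluoroacetate without touching the new ester or the lactone; the malate stereocenter is retained because no bond to it is broken.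

## Compound list

1 | 12-hydroxydodecanoic acid | OCCCCCCCCCCCC(=O)O | starting material
2 | benzyl 12-(benzyloxy)dodecanoate | O=C(OCc1ccccc1)CCCCCCCCCCCOCc1ccccc1 | intermediate
3 | dibenzyl oxalate | O=C(OCc1ccccc1)C(=O)OCc1ccccc1 | starting material
4 | dibenzyl 2-[10-(benzyloxy)decyl]-3-oxobutanedioate (racemic) | O=C(OCc1ccccc1)C(=O)C(CCCCCCCCCCOCc1ccccc1)C(=O)OCc1ccccc1 | intermediate
5 | 3,3,3-triethoxyprop-1-yne | C#CC(OCC)(OCC)OCC | starting material
6 | dibenzyl (2R,3S)-3-[10-(benzyloxy)decyl]-2-hydroxy-2-(3,3,3-triethoxyprop-1-yn-1-yl)butanedioate | C(c1ccccc1)OCCCCCCCCCC[C@H](C(=O)OCc1ccccc1)[C@](O)(C(=O)OCc1ccccc1)C#CC(OCC)(OCC)OCC | intermediate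
7 | (2S,3S)-2-hydroxy-3-(10-hydroxydecyl)-2-(3,3,3-triethoxypropyl)butanedioic acid (formed in the flask in step 4) | OCCCCCCCCCC[C@H](C(=O)O)[C@](O)(C(=O)O)CCC(OCC)(OCC)OCC | intermediate
8 | (2S)-2-[(1S)-1-carboxy-11-hydroxyundecyl]-5-oxooxolane-2-carboxylic acid | OCCCCCCCCCC[C@H](C(=O)O)[C@]1(C(=O)O)CCC(=O)O1 | intermediate
9 | (R)-malic acid | O=C(O)C[C@@H](O)C(=O)O | starting material
10 | (3R)-2,5-dioxooxolan-3-yl trifluoroacetate (formed in the flask in step 5) | O=C1C[C@@H](OC(=O)C(F)(F)F)C(=O)O1 | intermediate
11 | (2S)-2-[(1S)-1-carboxy-11-{[(2R)-3-carboxy-2-(trifluoroacetoxy)propanoyl]oxy}undecyl]-5-oxooxolane-2-carboxylic acid (formed in the flask in step 5) | O=C(O)C[C@@H](OC(=O)C(F)(F)F)C(=O)OCCCCCCCCCC[C@H](C(=O)O)[C@]1(C(=O)O)CCC(=O)O1 | intermediate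
12 | (2S)-2-[(1S)-1-carboxy-11-{[(2R)-3-carboxy-2-hydroxypropanoyl]oxy}undecyl]-5-oxooxolane-2-carboxylic acid (CNP0457473.4) | O=C(O)C[C@@H](O)C(=O)OCCCCCCCCCC[C@H](C(=O)O)[C@]1(C(=O)O)CCC(=O)O1 | target

## Step count and risks

Total steps: 5. Longest linear sequence: 5 (1 → 2 → 4 → 6 → 8 → 12).

**Step 3 (highest risk).** Three things can go wrong:
- The acidic keto diester may sit on zinc as an unreactive enolate.
- The relative configuration may come out unlike if the neighbouring ester takes the anti (Felkin) position instead of chelating.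
- The zinc alkoxide of 6 may revert by retro-addition or retro-aldol at 50 °C.

Fallback (sets out from 4, rejoins at 8): a reductive ketyl–olefin coupling replaces the catalytic alkynylation. 4 and benzyl acrylate are treated with SmI2 (2.5 equiv) and t-BuOH in THF at −78 °C. The samarium-bound ketyl of the keto ester adds to the acrylate β-carbon and the tertiary alkoxide lactonises with loss of benzyl alcohol. Samarium chelation between the ketone and the neighbouring ester puts the new bond anti to the decyl chain, so the lactone forms as the racemic like pair: benzyl (2S)-2-[(2S)-1,12-bis(benzyloxy)-1-oxododecan-2-yl]-5-oxooxolane-2-carboxylate F1 and its mirror image benzyl (2R)-2-[(2R)-1,12-bis(benzyloxy)-1-oxododecan-2-yl]-5-oxooxolane-2-carboxylate F2. Preparative chiral SFC separates them. F1 is hydrogenolysed (H2, 10% Pd/C, THF) to 8 and F2 is discarded.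

**Step 4.** Pd/C may hydrogenolyse the tertiary propargylic or allylic C–O bond during alkyne reduction. The free acids may also be ethylated by the ortho ester before it lactonises.

Fallback (sets out from 6, rejoins at 8): a stepwise sequence with lactonisation before debenzylation. The alkyne alone is saturated over 5% Rh/Al2O3 (H2, EtOAc, trace Et3N), which leaves benzyl groups and the tertiary C–O bond intact. This gives dibenzyl (2S,3S)-3-[10-(benzyloxy)decyl]-2-hydroxy-2-(3,3,3-triethoxypropyl)butanedioate F3. Pyridinium p-toluenesulfonate in wet THF converts F3 into the lactone benzyl (2S)-2-[(2S)-1,12-bis(benzyloxy)-1-oxododecan-2-yl]-5-oxooxolane-2-carboxylate F4 with loss of three ethanol. F4 is purified on silica and only then debenzylated (H2, 10% Pd/C, THF) to 8.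

**Step 5.** The anhydride may open partly at C-4, and the free acids of 8 may form mixed anhydrides that lead to oligomers.

Fallback (sets out from 9, rejoins at 12): a pre-differentiated malate donor replaces the anhydride. 9 is converted with 2,2-dimethoxypropane and p-toluenesulfonic acid (cat.) into the acetonide 2-[(4R)-2,2-dimethyl-5-oxo-1,3-dioxolan-4-yl]acetic acid F5. In F5, C-1 and the hydroxyl are tied up as the dioxolanone, and only that carbonyl is active in acyl transfer. With Et3N (to hold all carboxylic acids as unreactive carboxylates) and 4-(dimethylamino)pyridine (cat.) in THF at 40 °C, the alcohol of 8 opens the dioxolanone and acetone is expelled. Acidic work-up gives 12 with unambiguous 1-ester regiochemistry.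

## Further compounds

F1 | step 3 | benzyl (2S)-2-[(2S)-1,12-bis(benzyloxy)-1-oxododecan-2-yl]-5-oxooxolane-2-carboxylate | C(c1ccccc1)OCCCCCCCCCC[C@H](C(=O)OCc1ccccc1)[C@]1(C(=O)OCc2ccccc2)CCC(=O)O1
F2 | step 3 | benzyl (2R)-2-[(2R)-1,12-bis(benzyloxy)-1-oxododecan-2-yl]-5-oxooxolane-2-carboxylate | C(c1ccccc1)OCCCCCCCCCC[C@@H](C(=O)OCc1ccccc1)[C@@]1(C(=O)OCc2ccccc2)CCC(=O)O1
F3 | step 4 | dibenzyl (2S,3S)-3-[10-(benzyloxy)decyl]-2-hydroxy-2-(3,3,3-triethoxypropyl)butanedioate | C(c1ccccc1)OCCCCCCCCCC[C@H](C(=O)OCc1ccccc1)[C@](O)(C(=O)OCc1ccccc1)CCC(OCC)(OCC)OCC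
F4 | step 4 | benzyl (2S)-2-[(2S)-1,12-bis(benzyloxy)-1-oxododecan-2-yl]-5-oxooxolane-2-carboxylate | C(c1ccccc1)OCCCCCCCCCC[C@H](C(=O)OCc1ccccc1)[C@]1(C(=O)OCc2ccccc2)CCC(=O)O1
F5 | step 5 | 2-[(4R)-2,2-dimethyl-5-oxo-1,3-dioxolan-4-yl]acetic acid | OC(=O)C[C@H]1OC(C)(C)OC1=O
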